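**Retrosynthetic overview**

1. No ring is formed: both benzene rings are bought. Phloroglucinol 1 and benzonitrile 2 give, through ketiminium salt 3, the symmetric 2,4,6-trihydroxybenzophenone 4.
2. The C10 chain comes from sulcatone 5: trisylhydrazide 6 gives hydrazone 7, which is coupled with chloroacetyl Weinreb amide 8 through vinyllithium 9 to give chloro enone 10. CBS reduction to chlorohydrin 11 sets the only stereocentre.
3. Key disconnection (last bond made): aryl–CH2. Epoxide 12, formed in the flask from 11, is opened at its CH2 by a ring carbon of the dianion of 4. The ring is dearomatised and loses its twofold symmetry (dienone 13), then tautomerises to the target 14.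
4. The carbinol carbon is never a reacting centre after step 4, so (S)-11 maps onto (R)-14 (the descriptor changes only through CIP priorities).

Assumption: sulcatone, 2,4,6-triisopropylbenzenesulfonohydrazide, 2-chloro-N-methoxy-N-methylacetamide and (S)-2-methyl-CBS-oxazaborolidine are taken as commercially available; the target is the (R)-alcohol as drawn.

**Route**

Step 1
Reactants: 1 phloroglucinol (benzene-1,3,5-triol, anhydrous); 2 benzonitrile
Product: 4 2,4,6-trihydroxybenzophenone, via ketiminium chloride 3 (not isolated)
Conditions: HCl (g), ZnCl2 (0.3 equiv), Et2O, 0 °C to rt; then H2O, reflux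
Reagents that add atoms: water, O
Why: Houben–Hoesch acylation, in which the nitrilium species from 2 attacks the very electron-rich ring of 1 once only (the precipitated ketiminium salt 3 is deactivated) and boiling water hydrolyses 3 to the ketone; no stereocentre.

Step 2
Reactants: 5 sulcatone (6-methylhept-5-en-2-one); 6 2,4,6-triisopropylbenzenesulfonohydrazide
Product: 7 (E)-trisylhydrazone of sulcatone
Conditions: MeOH, cat. HCl, rt; crystallise
Reagents that add atoms: none
Why: Acid-catalysed hydrazone condensation, which gives the crystalline (E)-hydrazone and leaves the trisubstituted alkene untouched; no stereocentre.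

Step 3
Reactants: 7 (E)-trisylhydrazone of sulcatone; 8 2-chloro-N-methoxy-N-methylacetamide
Product: 10 1-chloro-7-methyl-3-methylideneoct-6-en-2-one, via vinyllithium 9 (not isolated)
Conditions: n-BuLi (2.1 equiv), TMEDA–hexane, −78 to 0 °C; then 8, THF, −78 °C; cold aq NH4Cl
Reagents that add atoms: none
Why: Shapiro reaction followed by Weinreb ketone synthesis, in which the hydrazone dianion (deprotonated at the methyl group syn to the sulfonamide nitrogen) loses sulfinate and N2 to give the 1,1-disubstituted vinyllithium 9, which adds once to 8 through a chelated tetrahedral intermediate that releases the ketone only on quench; no stereocentre.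

Step 4
Reactants: 10 1-chloro-7-methyl-3-methylideneoct-6-en-2-one
Product: 11 (2S)-1-chloro-7-methyl-3-methylideneoct-6-en-2-ol
Conditions: (S)-2-methyl-CBS-oxazaborolidine (0.2 equiv), catecholborane (1.5 equiv), toluene, −78 °C; then MeOH; SiO2
Reagents that add atoms: none
Why: Corey–Bakshi–Shibata reduction, in which the conjugated α-branched alkenyl group is the large substituent and CH2Cl the small one, so the (S)-catalyst gives the (S)-chlorohydrin (same sense as phenacyl chloride to (S)-2-chloro-1-phenylethanol), while catecholborane at −78 °C reduces 1,2 and does not hydroborate the alkenes.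

Step 5
Reactants: 4 2,4,6-trihydroxybenzophenone (3 equiv, excess recovered); 11 (2S)-1-chloro-7-methyl-3-methylideneoct-6-en-2-ol
Product: 14 phenyl{2,4,6-trihydroxy-3-[(2R)-2-hydroxy-7-methyl-3-methylideneoct-6-en-1-yl]phenyl}methanone, via epoxide 12 (not isolated), via dienone 13 (not isolated)
Conditions: LiOH (7 equiv), degassed H2O/t-BuOH 9:1, Ar, 0 to 40 °C; then 1 M HCl to pH 4, 0 °C
Reagents that add atoms: none
Why: Proposed new method: hydroxide first closes 11 to epoxide 12 (intramolecular Williamson, carbinol carbon untouched), and the dianion of 4, a vinylogous triketone enolate whose oxygens are hydrogen-bonded by water, then attacks the unhindered epoxide CH2 in an SN2 step through ring carbon 3 (identical to carbon 5, so one regioisomer only) to give the dearomatised dienone 13, which enolises back to the arene; the stereocentre is carried unchanged from (S)-11 and is named (R) in 14 only because CIP priorities change; the closest known reactions are the C-prenylation and C-geranylation of acylphloroglucinols with allylic bromides in aqueous KOH, their C-methylation with MeI/NaOMe, and the opening of vinyl epoxides at the terminal carbon by malonate-type carbanions when no palladium or Lewis acid is present (alkylative dearomatisation then rearomatisation, a Friedel–Crafts-type C-alkylation of a phenolate).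

**Compound list**

1 | phloroglucinol (benzene-1,3,5-triol) | Oc1cc(O)cc(O)c1 | starting material
2 | benzonitrile | N#Cc1ccccc1 | starting material
3 | phenyl(2,4,6-trihydroxyphenyl)methaniminium chloride (not isolated) | [NH2+]=C(c1ccccc1)c1c(O)cc(O)cc1O.[Cl-] | intermediate
4 | 2,4,6-trihydroxybenzophenone | O=C(c1ccccc1)c1c(O)cc(O)cc1O | intermediate
5 | sulcatone (6-methylhept-5-en-2-one) | CC(=O)CCC=C(C)C | starting material
6 | 2,4,6-triisopropylbenzenesulfonohydrazide | CC(C)c1cc(C(C)C)c(S(=O)(=O)NN)c(C(C)C)c1 | starting material
7 | N'-[(2E)-6-methylhept-5-en-2-ylidene]-2,4,6-triisopropylbenzenesulfonohydrazide | C/C(CCC=C(C)C)=N\NS(=O)(=O)c1c(C(C)C)cc(C(C)C)cc1C(C)C | intermediate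
8 | 2-chloro-N-methoxy-N-methylacetamide | CON(C)C(=O)CCl | starting material
9 | (6-methylhepta-1,5-dien-2-yl)lithium (not isolated) | [Li]C(=C)CCC=C(C)C | intermediate
10 | 1-chloro-7-methyl-3-methylideneoct-6-en-2-one | C=C(CCC=C(C)C)C(=O)CCl | intermediate
11 | (2S)-1-chloro-7-methyl-3-methylideneoct-6-en-2-ol | C=C(CCC=C(C)C)[C@H](O)CCl | intermediate
12 | (2S)-2-(6-methylhepta-1,5-dien-2-yl)oxirane (not isolated) | C=C(CCC=C(C)C)[C@H]1CO1 | intermediate
13 | 4-benzoyl-3,5-dihydroxy-6-[(2R)-2-hydroxy-7-methyl-3-methylideneoct-6-en-1-yl]cyclohexa-2,4-dien-1-one (dearomatised keto tautomer, both epimers at ring carbon 6, not isolated) | C=C(CCC=C(C)C)[C@H](O)CC1C(=O)C=C(O)C(C(=O)c2ccccc2)=C1O | intermediate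
14 | phenyl{2,4,6-trihydroxy-3-[(2R)-2-hydroxy-7-methyl-3-methylideneoct-6-en-1-yl]phenyl}methanone | C=C(CCC=C(C)C)[C@H](O)Cc1c(O)cc(O)c(C(=O)c2ccccc2)c1O | target

**Step count**

Total steps: 5. Longest linear sequence: 4 (5 → 7 → 10 → 11 → 14).

**Steps most likely to fail, with fallbacks**

Step 5 (O-alkylation or double alkylation instead of mono C-alkylation). The fallback sets out from 1 and 11 and comes back at 14. Phloroglucinol 1 is protected (MOMCl, i-Pr2NEt, CH2Cl2) as 1,3,5-tris(methoxymethoxy)benzene F1, and 11 is closed with aq NaOH/Et2O to epoxide 12, now isolated. F1 is lithiated between two MOM ethers (n-BuLi, THF, 0 °C) and the aryllithium opens 12 at its CH2 without Lewis acid or copper (hard carbanions attack the terminal carbon of vinyl epoxides under these conditions) to give (2R)-7-methyl-3-methylidene-1-[2,4,6-tris(methoxymethoxy)phenyl]oct-6-en-2-ol F2. A second lithiation on the lithium alkoxide (n-BuLi, 2.2 equiv) and N-methoxy-N-methylbenzamide give {3-[(2R)-2-hydroxy-7-methyl-3-methylideneoct-6-en-1-yl]-2,4,6-tris(methoxymethoxy)phenyl}(phenyl)methanone F3. Dilute HCl in MeOH at 40 °C removes the three MOM groups and gives 14.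

Step 4 (low ee if CH2Cl and the alkenyl group are poorly differentiated). The fallback sets out from 10 and comes back at 12. Luche reduction (NaBH4, CeCl3·7H2O, MeOH, −78 °C) gives racemic 1-chloro-7-methyl-3-methylideneoct-6-en-2-ol F4, and aq NaOH closes it to racemic 2-(6-methylhepta-1,5-dien-2-yl)oxirane F5. Jacobsen hydrolytic kinetic resolution follows, with (salen)Co(OAc) (salen = N,N'-bis(3,5-di-tert-butylsalicylidene)cyclohexane-1,2-diamine dianion, trivalent cobalt) and 0.55 equiv H2O. The catalyst enantiomer is the one that hydrolyses the (R)-epoxide, which is the (S,S)-complex by the propylene oxide precedent. It leaves (S)-12 and removes the other half as (2R)-7-methyl-3-methylideneoct-6-ene-1,2-diol F6. Step 5 is then run with isolated 12 in place of 11.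

Step 3 (α-deprotonation of amide 8 by the vinyllithium, or a poor Shapiro step). The fallback sets out from 5 and comes back at 10. Kinetic enolisation of 5 (LiN(i-Pr)2, THF, −78 °C) and trapping with PhNTf2 give 6-methylhepta-1,5-dien-2-yl trifluoromethanesulfonate F7. Methoxycarbonylation (Pd(OAc)2, PPh3, CO 1 atm, MeOH, Et3N, DMF, 60 °C) gives methyl 6-methyl-2-methylidenehept-5-enoate F8. Chloromethyllithium made in the flask (ICH2Cl, MeLi·LiBr, THF, −78 °C) adds once to the ester and gives 10 on quench.

**Further compounds**

F1 | step 5 | 1,3,5-tris(methoxymethoxy)benzene | COCOc1cc(OCOC)cc(OCOC)c1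
F2 | step 5 | (2R)-7-methyl-3-methylidene-1-[2,4,6-tris(methoxymethoxy)phenyl]oct-6-en-2-ol | C=C(CCC=C(C)C)[C@H](O)Cc1c(OCOC)cc(OCOC)cc1OCOC
F3 | step 5 | {3-[(2R)-2-hydroxy-7-methyl-3-methylideneoct-6-en-1-yl]-2,4,6-tris(methoxymethoxy)phenyl}(phenyl)methanone | C=C(CCC=C(C)C)[C@H](O)Cc1c(OCOC)cc(OCOC)c(C(=O)c2ccccc2)c1OCOC
F4 | step 4 | racemic 1-chloro-7-methyl-3-methylideneoct-6-en-2-ol | C=C(CCC=C(C)C)C(O)CCl
F5 | step 4 | racemic 2-(6-methylhepta-1,5-dien-2-yl)oxirane | C=C(CCC=C(C)C)C1CO1
F6 | step 4 | (2R)-7-methyl-3-methylideneoct-6-ene-1,2-diol | C=C(CCC=C(C)C)[C@@H](O)CO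
F7 | step 3 | 6-methylhepta-1,5-dien-2-yl trifluoromethanesulfonate | C=C(CCC=C(C)C)OS(=O)(=O)C(F)(F)F
F8 | step 3 | methyl 6-methyl-2-methylidenehept-5-enoate | C=C(CCC=C(C)C)C(=O)OC
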